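**Plan**

- Locants are those of the 3,7-dioxabicyclo[3.3.0]octane core: C2 bears the 3,4,5-trimethoxyphenyl group, C6 the 3-hydroxy-4,5-dimethoxyphenyl group. Retrosynthetically the phenol is masked as a benzyl ether, the C8 methylene is traced back to a lactone carbonyl, and C1–C2 and C4–C5 of ring A (C1–C2–O3–C4–C5) are cut together.
- Enabling feature: in ring A the unit C2–O3–C4 is attached only to the adjacent carbons C1 and C5. It is therefore an aryl carbonyl ylide, and C1=C5 is the α,β-double bond of a butenolide, ring B (C1–C5–C6–O7–C8), which already holds C6, O7 and C8.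
- Ring B is cut further at C1=C5 (ring-closing metathesis), O7–C8 (acrylate ester) and C5–C6 (vinyl addition to the aldehyde).
- Forward: ring B is made first, ring A is closed onto it by the (3+2) cycloaddition, then C8 is reduced and the phenol released.
- Stereochemistry: C6 comes from a lipase resolution of the allylic alcohol. C5 and C1 follow from addition anti to the C6 aryl group with suprafacial bond formation (cis fusion). C2 follows from the exo placement of its aryl group.

Key step: step 8

Remark: both aromatic starting materials are taken as purchasable; the core is C2-symmetric in its stereochemistry (both aryl-bearing carbons S, both bridgeheads R), so the assignment of the two aryl groups to C2 and C6 is only a matter of numbering.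

**Step 1**
Reactants: 1 3,4,5-trimethoxybenzyl alcohol
Product: 3 (3,4,5-trimethoxyphenyl)(trimethylsilyl)methanol (racemic), via benzyl trimethylsilyl ether 2 (not isolated)
Conditions: n-BuLi, THF, −78 °C; Me3SiCl, −78 → 0 °C; t-BuLi, −78 → −30 °C; AcOH, −78 °C
Reagents that add atoms: chlorotrimethylsilane, C[Si](C)(C)Cl
Why: O-silylation gives 2, t-BuLi lithiates its benzylic, oxygen-bearing CH2, and the carbanion undergoes the retro-Brook (1,2-silyl O→C) rearrangement driven by formation of the lithium alkoxide; cold protonation gives the racemic carbinol, whose stereocentre is lost later in the ylide.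

**Step 2**
Reactants: 3 (3,4,5-trimethoxyphenyl)(trimethylsilyl)methanol
Product: 4 chloromethyl (3,4,5-trimethoxyphenyl)(trimethylsilyl)methyl ether (racemic)
Conditions: (CH2O)n, Me3SiCl, CH2Cl2, 0 °C → rt; concentrated and used crude
Reagents that add atoms: paraformaldehyde (formaldehyde unit), C=O; chlorotrimethylsilane, C[Si](C)(C)Cl
Why: Chloromethylation of an alcohol: the hemiformal formed with formaldehyde is converted by Me3SiCl into the chloromethyl ether under mild conditions that the benzylic C–Si bond should tolerate, and the moisture-sensitive product is carried on without purification.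

**Step 3**
Reactants: 5 3-hydroxy-4,5-dimethoxybenzaldehyde
Product: 6 3-(benzyloxy)-4,5-dimethoxybenzaldehyde
Conditions: BnBr, K2CO3, DMF, rt
Reagents that add atoms: benzyl bromide, BrCc1ccccc1
Why: Williamson ether synthesis on the phenoxide; the benzyl ether withstands Grignard addition, metathesis, fluoride, hydride and the later BF3·OEt2/Et3SiH reduction (where an acetal-type group could be cleaved or reduced to a methyl ether) and is removed at the end under neutral conditions.

**Step 4**
Reactants: 6 3-(benzyloxy)-4,5-dimethoxybenzaldehyde; 7 vinylmagnesium bromide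
Product: 8 1-[3-(benzyloxy)-4,5-dimethoxyphenyl]prop-2-en-1-ol (racemic)
Conditions: THF, −78 → 0 °C; sat. aq. NH4Cl
Reagents that add atoms: none
Why: Grignard 1,2-addition to the aryl aldehyde forms the C5–C6 bond and gives the racemic allylic alcohol.

**Step 5**
Reactants: 8 1-[3-(benzyloxy)-4,5-dimethoxyphenyl]prop-2-en-1-ol (racemic)
Product: 9 (S)-1-[3-(benzyloxy)-4,5-dimethoxyphenyl]prop-2-en-1-ol
Conditions: vinyl acetate, immobilised Candida antarctica lipase B, MTBE, 30 °C, stopped a little past half conversion; chromatography
Reagents that add atoms: none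
Why: Lipase-catalysed kinetic resolution by transesterification: with aryl as the large and vinyl as the medium substituent the enzyme should acylate the R enantiomer, so the S alcohol (the future C6) remains and is separated from the R acetate, and running slightly past half conversion secures its enantiomeric purity.

**Step 6**
Reactants: 9 (S)-1-[3-(benzyloxy)-4,5-dimethoxyphenyl]prop-2-en-1-ol; 10 acryloyl chloride
Product: 11 (S)-1-[3-(benzyloxy)-4,5-dimethoxyphenyl]prop-2-en-1-yl acrylate
Conditions: Et3N, CH2Cl2, 0 °C
Reagents that add atoms: none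
Why: O-Acylation with an acid chloride under amine base forms the O7–C8 bond without touching the C–O bond of the stereocentre, so the configuration is retained.

**Step 7**
Reactants: 11 (S)-1-[3-(benzyloxy)-4,5-dimethoxyphenyl]prop-2-en-1-yl acrylate
Product: 12 (S)-5-[3-(benzyloxy)-4,5-dimethoxyphenyl]furan-2(5H)-one
Conditions: second-generation Grubbs catalyst (H2IMes)(PCy3)Cl2Ru=CHPh (5 mol %), CH2Cl2 (0.01 M), 40 °C
Reagents that add atoms: none
Why: Ring-closing metathesis between the acrylate and vinyl groups closes ring B as the butenolide with loss of ethene, under neutral conditions that leave the acidic C6–H stereocentre untouched.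

**Step 8**
Reactants: 4 chloromethyl (3,4,5-trimethoxyphenyl)(trimethylsilyl)methyl ether; 12 (S)-5-[3-(benzyloxy)-4,5-dimethoxyphenyl]furan-2(5H)-one
Product: 14 (1S,2S,5R,6S)-6-[3-(benzyloxy)-4,5-dimethoxyphenyl]-2-(3,4,5-trimethoxyphenyl)-3,7-dioxabicyclo[3.3.0]octan-8-one, via carbonyl ylide 13 (not isolated)
Conditions: CsF (added in portions), MeCN, rt
Reagents that add atoms: none
Why: Fluoride attacks silicon of 4 while chloride leaves (1,3-elimination), releasing the non-stabilised carbonyl ylide 13, which adds in a concerted, suprafacial (3+2) fashion across the electron-poor C1=C5 bond of 12 and forms C1–C2 and C4–C5 in one operation. The closest known reaction type is the fluoride-triggered carbonyl ylide cycloaddition of α-silyl chloromethyl ethers with acrylates, enones and unsaturated lactones. Ring A (C1–C2–O3–C4–C5) closes by this intermolecular 1,3-dipolar cycloaddition; both new bonds form on the same face of the alkene, so the ring fusion can only be cis. C5 and C1 are set by approach of the dipole anti to the C6 aryl group, that is by the stereocentre of 12, and C2 by the exo orientation of the trimethoxyphenyl group, which keeps it on the convex face away from the lactone ring. The step needs CH2-to-β regiochemistry, which the polarisation of the ylide should secure: the aryl group stabilises the oxocarbenium end and leaves the larger HOMO coefficient on the CH2 terminus, which pairs with C5, the site of the largest LUMO coefficient of the butenolide. Because the C6–H of 12 is acidic, CsF is added in portions to a mixture of both partners so that free fluoride does not build up.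

**Step 9**
Reactants: 14 (1S,2S,5R,6S)-6-[3-(benzyloxy)-4,5-dimethoxyphenyl]-2-(3,4,5-trimethoxyphenyl)-3,7-dioxabicyclo[3.3.0]octan-8-one
Product: 15 (1S,2S,5R,6S)-6-[3-(benzyloxy)-4,5-dimethoxyphenyl]-2-(3,4,5-trimethoxyphenyl)-3,7-dioxabicyclo[3.3.0]octan-8-ol (both C8 epimers)
Conditions: i-Bu2AlH, CH2Cl2, −78 °C; aq. potassium sodium tartrate
Reagents that add atoms: none
Why: Partial reduction of a γ-lactone with i-Bu2AlH at low temperature stops at the aluminium hemiacetal, which gives the lactol on work-up; the configuration at C8 is of no consequence.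

**Step 10**
Reactants: 15 (1S,2S,5R,6S)-6-[3-(benzyloxy)-4,5-dimethoxyphenyl]-2-(3,4,5-trimethoxyphenyl)-3,7-dioxabicyclo[3.3.0]octan-8-ol
Product: 16 (1R,2S,5R,6S)-6-[3-(benzyloxy)-4,5-dimethoxyphenyl]-2-(3,4,5-trimethoxyphenyl)-3,7-dioxabicyclo[3.3.0]octane
Conditions: Et3SiH, BF3·OEt2, CH2Cl2, −78 → −40 °C
Reagents that add atoms: none
Why: Ionic hydrogenation: BF3·OEt2 ionises the lactol to the cyclic oxocarbenium ion at C8, which Et3SiH reduces to the methylene group; at low temperature the lactol should ionise far faster than the benzylic ethers at C2 and C6, so those stereocentres are kept.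

**Step 11**
Reactants: 16 (1R,2S,5R,6S)-6-[3-(benzyloxy)-4,5-dimethoxyphenyl]-2-(3,4,5-trimethoxyphenyl)-3,7-dioxabicyclo[3.3.0]octane
Product: 17 (1R,2S,5R,6S)-6-(3-hydroxy-4,5-dimethoxyphenyl)-2-(3,4,5-trimethoxyphenyl)-3,7-dioxabicyclo[3.3.0]octane (CNP0181235.1)
Conditions: H2 (1 atm), Pd/C, EtOAc, rt
Reagents that add atoms: none
Why: Catalytic hydrogenolysis of the aryl benzyl ether frees the phenol under neutral conditions; the reaction is stopped as soon as 16 is consumed so that the benzylic C2–O3 and C6–O7 bonds of the furofuran are not cleaved.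

**Compound list**

1 | 3,4,5-trimethoxybenzyl alcohol | COc1cc(CO)cc(OC)c1OC | starting material
2 | trimethyl[(3,4,5-trimethoxybenzyl)oxy]silane (not isolated) | COc1cc(CO[Si](C)(C)C)cc(OC)c1OC | intermediate
3 | (3,4,5-trimethoxyphenyl)(trimethylsilyl)methanol (racemic) | COc1cc(C(O)[Si](C)(C)C)cc(OC)c1OC | intermediate
4 | chloromethyl (3,4,5-trimethoxyphenyl)(trimethylsilyl)methyl ether (racemic) | COc1cc(C(OCCl)[Si](C)(C)C)cc(OC)c1OC | intermediate
5 | 3-hydroxy-4,5-dimethoxybenzaldehyde | COc1cc(C=O)cc(O)c1OC | starting material
6 | 3-(benzyloxy)-4,5-dimethoxybenzaldehyde | COc1cc(C=O)cc(OCc2ccccc2)c1OC | intermediate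
7 | vinylmagnesium bromide | C=C[Mg]Br | starting material
8 | 1-[3-(benzyloxy)-4,5-dimethoxyphenyl]prop-2-en-1-ol (racemic) | C=CC(O)c1cc(OC)c(OC)c(OCc2ccccc2)c1 | intermediate
9 | (S)-1-[3-(benzyloxy)-4,5-dimethoxyphenyl]prop-2-en-1-ol | C=C[C@H](O)c1cc(OC)c(OC)c(OCc2ccccc2)c1 | intermediate
10 | acryloyl chloride | C=CC(=O)Cl | starting material
11 | (S)-1-[3-(benzyloxy)-4,5-dimethoxyphenyl]prop-2-en-1-yl acrylate | C=C[C@H](OC(=O)C=C)c1cc(OC)c(OC)c(OCc2ccccc2)c1 | intermediate
12 | (S)-5-[3-(benzyloxy)-4,5-dimethoxyphenyl]furan-2(5H)-one | O=C1C=C[C@@H](c2cc(OC)c(OC)c(OCc3ccccc3)c2)O1 | intermediate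
13 | carbonyl ylide ArCH=O(+)–CH2(−), Ar = 3,4,5-trimethoxyphenyl (not isolated) | COc1cc(C=[O+][CH2-])cc(OC)c1OC | intermediate
14 | (1S,2S,5R,6S)-6-[3-(benzyloxy)-4,5-dimethoxyphenyl]-2-(3,4,5-trimethoxyphenyl)-3,7-dioxabicyclo[3.3.0]octan-8-one (cis-fused, both aryl groups exo) | COc1cc([C@H]2OC[C@H]3[C@@H]2C(=O)O[C@@H]3c4cc(OCc5ccccc5)c(OC)c(OC)c4)cc(OC)c1OC | intermediate
15 | (1S,2S,5R,6S)-6-[3-(benzyloxy)-4,5-dimethoxyphenyl]-2-(3,4,5-trimethoxyphenyl)-3,7-dioxabicyclo[3.3.0]octan-8-ol (both C8 epimers) | COc1cc([C@H]2OC[C@H]3[C@@H]2C(O)O[C@@H]3c4cc(OCc5ccccc5)c(OC)c(OC)c4)cc(OC)c1OC | intermediate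
16 | (1R,2S,5R,6S)-6-[3-(benzyloxy)-4,5-dimethoxyphenyl]-2-(3,4,5-trimethoxyphenyl)-3,7-dioxabicyclo[3.3.0]octane | COc1cc([C@H]2OC[C@H]3[C@@H]2CO[C@@H]3c4cc(OCc5ccccc5)c(OC)c(OC)c4)cc(OC)c1OC | intermediate
17 | (1R,2S,5R,6S)-6-(3-hydroxy-4,5-dimethoxyphenyl)-2-(3,4,5-trimethoxyphenyl)-3,7-dioxabicyclo[3.3.0]octane | COc1cc([C@H]2OC[C@H]3[C@@H]2CO[C@@H]3c2cc(OC)c(OC)c(OC)c2)cc(O)c1OC | target

**Step count**

Total step count: 11. Longest linear sequence: 9 steps (steps 3 to 11, from 5).

**Steps most likely to fail**

Step 8. The dipole may add with the wrong regiochemistry or with poor exo/endo selectivity at C2, the facial selectivity may be incomplete, or fluoride may erode the C6 stereocentre by reversible γ-deprotonation of the butenolide. The fallback sets out from 9 and builds the bicycle by a radical route instead of a cycloaddition. Epoxidation of the vinyl group (mCPBA, NaHCO3, CH2Cl2, rt) should give epoxy alcohol F1; its epoxide carbon later becomes a planar radical, so both epimers serve. (E)-3,4,5-Trimethoxycinnamyl bromide F2 is made from the commercial cinnamyl alcohol (PBr3, Et2O, 0 °C) and used to alkylate the alkoxide of F1 (NaH, THF, 0 °C), giving epoxy ether F3. Cp2TiCl (trivalent titanium, from Cp2TiCl2 and Zn in THF) should open the epoxide to the secondary radical at C5. This radical cyclises 5-exo-trig onto the cinnamyl double bond (C5–C1, ring B), the benzylic radical at C2 is captured by a second Cp2TiCl, and I2 turns the C–Ti bond into a benzylic iodide that the titanium alkoxide on C4–O displaces to close ring A. The product is 16, where the fallback comes back to the route; steps 9 and 10 are then not needed. C6 is carried over from 9, the cyclisation places C4 trans to the C6 aryl group, the second closure forces the cis fusion, and the benzylic displacement should favour the exo aryl group at C2.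

Step 10. The Lewis acid may ionise the two electron-rich benzylic ether bonds in competition with the lactol, leading to epimerisation at C2 or C6 or to ring opening. The fallback sets out from 14 and avoids any cationic intermediate. LiAlH4 (THF, 0 °C) opens the lactone to diol F4 (primary C8–OH, benzylic C6–OH). MsCl in pyridine (0 °C → rt) sulfonylates the primary hydroxyl selectively to primary mesylate F5, which is not isolated: the C6 hydroxyl displaces it in a 5-exo-tet closure with retention at C6. This gives 16, where the route is rejoined.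

Step 1. Lithiation of the ring next to a methoxy group, or attack of the alkyllithium at silicon, may compete with benzylic lithiation, and the alkoxide may revert by Brook rearrangement on quenching. The fallback sets out from 1 and installs silicon by nucleophilic silyl addition instead of anionic migration. MnO2 (CH2Cl2, rt) oxidises 1 to 3,4,5-trimethoxybenzaldehyde F6. Copper-catalysed 1,2-addition of the silylboronate PhMe2Si–Bpin ((IPr)CuCl, NaOt-Bu, THF, rt; IPr = 1,3-bis(2,6-diisopropylphenyl)imidazol-2-ylidene) gives O-boryl α-silyl ether F7, which is not isolated and is cleaved with MeOH on work-up to α-silyl carbinol F8. Chloromethylation as in step 2 gives chloromethyl ether F9. F9 takes the place of 4 in step 8: fluoride removes the dimethylphenylsilyl group just as it removes trimethylsilyl, the same ylide 13 is formed, and the route is rejoined at 14.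

**Further compounds**

F1 | step 8 | (R)-[3-(benzyloxy)-4,5-dimethoxyphenyl](oxiran-2-yl)methanol, both epoxide epimers (carbinol centre spatially as in 9) | O[C@@H](C1CO1)c1cc(OC)c(OC)c(OCc2ccccc2)c1
F2 | step 8 | (E)-3,4,5-trimethoxycinnamyl bromide | COc1cc(/C=C/CBr)cc(OC)c1OC
F3 | step 8 | (E)-3,4,5-trimethoxycinnamyl ether of F1 | COc1cc(/C=C/CO[C@@H](C2CO2)c2cc(OC)c(OC)c(OCc3ccccc3)c2)cc(OC)c1OC
F4 | step 10 | diol from opening of ring B of 14: C8H2OH on C1, C6H(OH)Ar on C5, configurations as in 14 | COc1cc([C@H]2OC[C@@H]([C@@H]2CO)[C@H](O)c2cc(OCc3ccccc3)c(OC)c(OC)c2)cc(OC)c1OC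
F5 | step 10 | primary (C8) methanesulfonate of F4 | COc1cc([C@H]2OC[C@@H]([C@@H]2COS(C)(=O)=O)[C@H](O)c2cc(OCc3ccccc3)c(OC)c(OC)c2)cc(OC)c1OC
F6 | step 1 | 3,4,5-trimethoxybenzaldehyde | COc1cc(C=O)cc(OC)c1OC
F7 | step 1 | 2-{[dimethyl(phenyl)silyl](3,4,5-trimethoxyphenyl)methoxy}-4,4,5,5-tetramethyl-1,3,2-dioxaborolane (racemic) | COc1cc(C(OB2OC(C)(C)C(C)(C)O2)[Si](C)(C)c2ccccc2)cc(OC)c1OC
F8 | step 1 | [dimethyl(phenyl)silyl](3,4,5-trimethoxyphenyl)methanol (racemic) | COc1cc(C(O)[Si](C)(C)c2ccccc2)cc(OC)c1OC
F9 | step 1 | chloromethyl [dimethyl(phenyl)silyl](3,4,5-trimethoxyphenyl)methyl ether (racemic) | COc1cc(C(OCCl)[Si](C)(C)c2ccccc2)cc(OC)c1OC
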